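- The charge of Q is conserved: at any moment each part of it is J, something else, or still unreacted, and these fractions add up to the whole charge.

all flasks: D 16 mM (held); temperature 0 °C
- Friday's: Q 0.11 M; run made earlier
- alpha: Q 0.30 M; time 40 d
- delta: Q 0.10 M; time 20 d

- Friday's (time / d: J / %, Q / %): 0.625: 0.9, 83.6; 1.67: 10.3, 64.2; 3.00: 22.0, 44.9; 5.00: 41.9, 18.7; 8.00: 64.6, 0; 10.0: 69.9, 1.8; 12.0: 71.3, 0.7

(standard deviation of a reading: 1 percentage point)

1. the winner by amount of J, in percent of the Q charged; "neither" if no more than 2 percentage points parts them (alpha / delta / neither)
2. how much J is there at the end, in percent of the Q charged: alpha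
3. how much J is there at the end, in percent of the Q charged: delta

- Q is a solid; its amount is given per volume of the solution
- the numbers in the tables scatter with a standard deviation of 1 percentage point
- at the start none of D is in solution
- at the start none of Q is in solution
- what has only dissolved of Q counts as not reacted

- Friday's last reading has J at 71.3 % and solid Q at 0.7 %, so J stood at 71.8 % of what had left the solid. I carry this reading as the branch share (the selectivity), the fraction of reacted Q that ends as J: J at the end is the branch share times the reacted fraction of the charge.
- You may object that what has only dissolved counts as not reacted, so that Friday's J could still have been rising at that reading. It gained 1.4 percentage points over the last two readings, against a scatter of 1 point per reading.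
- You may also object that the share could drift during a run. While solid stood, between 1.67 d and 5.00 d, J gained 69.5 % of the Q lost, which is near the end value.
- The rule needs the charge to react in time. Friday's solid fell steadily, at a pace that clears one Friday charge in 7.32 d. Holding that pace per volume, I estimate about 20.0 d for alpha's charge and about 6.65 d for delta's.
- Clearing the solid is not the end: Friday's J stood at 64.6 % when Q read 0 %, and the readings went on for a tail of 4.00 d more. Alpha has 20.0 d left and delta 13.3 d, so the tail fits in both.
- My own reckoning therefore gives 71.8 % for both flasks. The forecast says neither, with 72 % for alpha and 71 % for delta, which is 0.8 points below mine for delta, on the grounds that “Selectivity is set at the same saturated concentration and the same D”.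
- The flasks give neither, with 73.4 % for alpha and 73.4 % for delta.

    G + X → J (k = 2.70 × 10⁻⁴ /M/s, Ea = 61.0 kJ/mol)
    G + X → E (k = 9.80 × 10⁻⁵ /M/s, Ea = 57.0 kJ/mol)
    D ⇌ X, rate k3*(csat - [X]) (kL = 0.00240 /s)
    Q ⇌ G, rate k4*(cs4 - [G]) while solid is left; crystals form when [G] > cs4 (solubility = 47.0 mM, k = 9.10 × 10⁻⁶ /s)
    (constants at 0 °C)

- Delta stops short of the whole charge because of the step from G + X to E: the run without that step reaches 99.8 %, so the branch share of 71.8 % carried the weight, standing 1.6 points below delta's end. A flask like delta kept at −25 °C has 70 % of its charge still there, solid or dissolved, so Friday's share gives 21.5 % J, and that flask holds 21.0 %.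

The runs stem from a simulated flask for an exercise; scatter was added.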